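Ring A is treated as a cyclopentenone, and the contiguous C1, C5 and C6 centres are built at once. In the target, quaternary C1 carries a methyl next to ring-fusion C5, and O–C4–C5–C6–O is an aldol pattern. Copper-catalysed asymmetric methyl addition to C1 of a 3-(3-methylbut-3-enyl)cyclopent-2-enone, followed by capture of the resulting enolate at C5 by acrolein, forms C1–CH3 and C5–C6 and sets all three centres. The two terminal alkenes that remain close ring B by metathesis. The C7=C8 alkene is then shifted to C8=C9 without disturbing C6, whose hydroxyl finally directs the epoxidation.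

Key step: step 2

Remark: atoms carry daucane numbers (ring A = cyclopentane C1–C5; ring B = cycloheptane C1, C5–C10; C1 angular methyl, C4 isopropyl carbinol, C6 ester oxygen, C8/C9 epoxide). α is the face of the C5 hydrogen and β that of the C1 methyl. The antipode of the carbene ligand in step 2 is assumed to be the one that gives the C1 configuration of the target.

Step 1
Reactants: 1 4-bromo-2-methylbut-1-ene; 2 3-ethoxycyclopent-2-enone
Product: 5 3-(3-methylbut-3-enyl)cyclopent-2-enone, via Grignard reagent 3 (not isolated), via bromomagnesium alkoxide 4 (not isolated)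
Conditions: Mg, THF, 23–40 °C; then 2, THF, 0 → 23 °C; then 1 M aq. HCl, 0 °C
Reagents that add atoms: water, O
Why: Stork–Danheiser sequence, in which the homoallylic Grignard reagent adds 1,2 to the vinylogous ester and cold dilute acid hydrolyses the enol ether and dehydrates the tertiary carbinol to the transposed 3-substituted enone while the isolated 1,1-disubstituted alkene stays untouched.

Step 2
Reactants: 5 3-(3-methylbut-3-enyl)cyclopent-2-enone; 6 trimethylaluminium; 7 acrolein
Product: 9 (2S,3S)-2-[(1S)-1-hydroxyprop-2-enyl]-3-methyl-3-(3-methylbut-3-enyl)cyclopentanone, via dimethylaluminium enolate 8 (not isolated)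
Conditions: Me3Al (2 equiv), Cu(OTf)2 (5 mol %), [Ag(NHC)]2 (2.5 mol %; NHC = enantiopure trans-4,5-diphenyl-1-(2,6-diethylphenyl)-3-(2-sulfonatophenyl)imidazolin-2-ylidene), THF, −78 °C; then acrolein (4 equiv), −78 °C; aq. KNaC4H4O6
Reagents that add atoms: trimethylaluminium (6), C[Al](C)C; acrolein (7), C=CC=O
Why: Transmetalation of Me3Al to copper gives (NHC)CuCH3, which transfers methyl to the β-carbon C1 of the enone and releases the dimethylaluminium enolate 8 regiospecifically across C4–C5; 8 then adds through C5 to the carbonyl of acrolein in a closed, aluminium-bridged six-membered chair (Zimmerman–Traxler) transition state. The closest known reaction type is the copper-catalysed enantioselective conjugate addition of trialkylaluminium reagents to β-substituted cyclic enones that creates quaternary centres, with aldol interception of the metal enolate. No ring is closed. C1 is set by the chiral carbene ligand on copper; C5 is set by approach of the aldehyde to the enolate face anti to the longer butenyl arm on the adjacent quaternary C1, which places C6 cis to the C1 methyl; C6 is set by the chair transition state of the ring-locked E enolate with the vinyl group equatorial, which gives the anti aldol. The step needs 1,4- and not 1,2-delivery of methyl, secured by copper catalysis, and 1,2- and not 1,4-attack on acrolein without enolate equilibration, secured by the oxophilic aluminium enolate at −78 °C.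

Step 3
Reactants: 9 (2S,3S)-2-[(1S)-1-hydroxyprop-2-enyl]-3-methyl-3-(3-methylbut-3-enyl)cyclopentanone; 10 tert-butyldimethylsilyl trifluoromethanesulfonate
Product: 11 (2S,3S)-2-[(1S)-1-(tert-butyldimethylsilyloxy)prop-2-enyl]-3-methyl-3-(3-methylbut-3-enyl)cyclopentanone
Conditions: 10 (1.3 equiv), 2,6-lutidine (2 equiv), CH2Cl2, −78 °C
Reagents that add atoms: tert-butyldimethylsilyl trifluoromethanesulfonate (10), CC(C)(C)[Si](C)(C)OS(=O)(=O)C(F)(F)F
Why: O-silylation of the secondary aldol hydroxyl with a silyl triflate and a hindered pyridine base is fast at −78 °C and never forms the alkoxide that would allow retro-aldol cleavage or epimerisation at C5.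

Step 4
Reactants: 11 (2S,3S)-2-[(1S)-1-(tert-butyldimethylsilyloxy)prop-2-enyl]-3-methyl-3-(3-methylbut-3-enyl)cyclopentanone; 12 isopropylmagnesium chloride
Product: 13 (1R,2S,3S)-2-[(1S)-1-(tert-butyldimethylsilyloxy)prop-2-enyl]-3-methyl-3-(3-methylbut-3-enyl)-1-(propan-2-yl)cyclopentan-1-ol
Conditions: anhydrous CeCl3 (2 equiv), iPrMgCl (2 equiv), THF, −78 → 0 °C; aq. NH4Cl
Reagents that add atoms: isopropylmagnesium chloride (12), CC(C)[Mg]Cl
Why: Organocerium 1,2-addition, in which weakly basic iPrCeCl2 adds to the hindered, enolisable ketone without enolisation or β-hydride reduction and enters the α face of C4 anti to the β-oriented side chain on C5, so that the new C4 hydroxyl is β and the isopropyl group α.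

Step 5
Reactants: 13 (1R,2S,3S)-2-[(1S)-1-(tert-butyldimethylsilyloxy)prop-2-enyl]-3-methyl-3-(3-methylbut-3-enyl)-1-(propan-2-yl)cyclopentan-1-ol
Product: 14 6α-(tert-butyldimethylsilyloxy)dauc-7-en-4β-ol
Conditions: second-generation Grubbs catalyst (H2IMes)(PCy3)Cl2Ru=CHPh (10 mol %), CH2Cl2 (0.005 M), 40 °C
Reagents that add atoms: none
Why: Ring-closing metathesis, in which the catalyst loads on the vinyl group and closes onto the 1,1-disubstituted alkene to give the trisubstituted C7=C8 cycloheptene, the trans arrangement of the two arms on C1 and C5 leading directly to the trans-fused bicycle with loss of ethene.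

Step 6
Reactants: 14 6α-(tert-butyldimethylsilyloxy)dauc-7-en-4β-ol
Product: 15 6α-(tert-butyldimethylsilyloxy)dauc-7-ene-4β,9-diol (both C9 epimers)
Conditions: SeO2 (0.5 equiv), tBuOOH (3 equiv, decane), CH2Cl2, 0 → 23 °C
Reagents that add atoms: selenium dioxide, O=[Se]=O; tert-butyl hydroperoxide, CC(C)(C)OO
Why: Riley allylic hydroxylation, in which the ene step bonds selenium to the less substituted C7 and removes a ring hydrogen from C9 on the more substituted alkene terminus and the [2,3]-sigmatropic shift returns oxygen to C9 with C7=C8 restored, the configuration at C9 being immaterial because that centre is erased in step 7.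

Step 7
Reactants: 15 6α-(tert-butyldimethylsilyloxy)dauc-7-ene-4β,9-diol
Product: 18 6α-(tert-butyldimethylsilyloxy)dauc-8-en-4β-ol, via allylic sulfonylhydrazine 16 (not isolated), via allylic diazene 17 (not isolated)
Conditions: 2-nitrobenzenesulfonohydrazide (3 equiv), PPh3 (3 equiv), diethyl azodicarboxylate (3 equiv), THF, −30 °C; then 23 °C
Reagents that add atoms: none
Why: Mitsunobu displacement of the C9 hydroxyl by the sulfonylhydrazide, loss of sulfinic acid on warming and retro-ene extrusion of N2 from the monoalkyl diazene (reductive 1,3-transposition of an allylic alcohol) deliver hydrogen to C7 and place the alkene regiospecifically at C8=C9, the tertiary C4 hydroxyl being inert to Mitsunobu activation.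

Step 8
Reactants: 18 6α-(tert-butyldimethylsilyloxy)dauc-8-en-4β-ol
Product: 19 dauc-8-ene-4β,6α-diol
Conditions: Bu4NF (3 equiv), THF, 23 → 45 °C; water
Reagents that add atoms: none
Why: Fluoride-induced cleavage of the silyl ether, with no other fluoride- or base-sensitive group present.

Step 9
Reactants: 19 dauc-8-ene-4β,6α-diol
Product: 20 8α,9α-epoxydaucane-4β,6α-diol
Conditions: VO(acac)2 (5 mol %), tBuOOH (1.5 equiv, decane), CH2Cl2, 0 → 23 °C
Reagents that add atoms: tert-butyl hydroperoxide, CC(C)(C)OO
Why: Hydroxyl-directed epoxidation, in which the homoallylic α-hydroxyl at C6 coordinates vanadium and the bound tBuOOH delivers oxygen to the α face of C8=C9, which is also the face remote from the angular C1 methyl, while the tertiary C4 hydroxyl is too far away to compete.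

Step 10
Reactants: 20 8α,9α-epoxydaucane-4β,6α-diol; 21 3,4-dimethoxybenzoyl chloride
Product: 22 8α,9α-epoxy-4β-hydroxydaucan-6α-yl 3,4-dimethoxybenzoate (CNP0251065.1)
Conditions: 21 (1.5 equiv), Et3N (3 equiv), 4-(dimethylamino)pyridine (0.2 equiv), CH2Cl2, 0 → 23 °C
Reagents that add atoms: 3,4-dimethoxybenzoyl chloride (21), COc1ccc(C(Cl)=O)cc1OC
Why: Nucleophile-catalysed acylation selects the secondary C6 hydroxyl over the tertiary C4 hydroxyl, and the amine-buffered medium leaves the epoxide intact.

Compound list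
1 | 4-bromo-2-methylbut-1-ene | CC(=C)CCBr | starting material
2 | 3-ethoxycyclopent-2-enone | CCOC1=CC(=O)CC1 | starting material
3 | (3-methylbut-3-enyl)magnesium bromide | CC(=C)CC[Mg]Br | intermediate
4 | bromomagnesium 3-ethoxy-1-(3-methylbut-3-enyl)cyclopent-2-en-1-olate (racemic) | CCOC1=CC(CCC(C)=C)(O[Mg]Br)CC1 | intermediate
5 | 3-(3-methylbut-3-enyl)cyclopent-2-enone | O=C1C=C(CCC(C)=C)CC1 | intermediate
6 | trimethylaluminium | C[Al](C)C | starting material
7 | acrolein | C=CC=O | starting material
8 | dimethylaluminium (S)-3-methyl-3-(3-methylbut-3-enyl)cyclopent-1-en-1-olate | C[Al](C)OC1=C[C@@](C)(CCC(C)=C)CC1 | intermediate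
9 | (2S,3S)-2-[(1S)-1-hydroxyprop-2-enyl]-3-methyl-3-(3-methylbut-3-enyl)cyclopentanone (side chain on C2 cis to the C3 methyl; anti aldol) | O[C@@H](C=C)[C@H]1C(=O)CC[C@]1(C)CCC(C)=C | intermediate
10 | tert-butyldimethylsilyl trifluoromethanesulfonate | CC(C)(C)[Si](C)(C)OS(=O)(=O)C(F)(F)F | starting material
11 | (2S,3S)-2-[(1S)-1-(tert-butyldimethylsilyloxy)prop-2-enyl]-3-methyl-3-(3-methylbut-3-enyl)cyclopentanone | CC(C)(C)[Si](C)(C)O[C@@H](C=C)[C@H]1C(=O)CC[C@]1(C)CCC(C)=C | intermediate
12 | isopropylmagnesium chloride | CC(C)[Mg]Cl | starting material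
13 | (1R,2S,3S)-2-[(1S)-1-(tert-butyldimethylsilyloxy)prop-2-enyl]-3-methyl-3-(3-methylbut-3-enyl)-1-(propan-2-yl)cyclopentan-1-ol | CC(C)(C)[Si](C)(C)O[C@@H](C=C)[C@H]1[C@](O)(C(C)C)CC[C@]1(C)CCC(C)=C | intermediate
14 | 6α-(tert-butyldimethylsilyloxy)dauc-7-en-4β-ol (trans-fused; 1β-methyl, 5α-H, 4α-isopropyl) | CC(C)(C)[Si](C)(C)O[C@H]1C=C(C)CC[C@@]2(C)CC[C@@](O)(C(C)C)[C@H]12 | intermediate
15 | 6α-(tert-butyldimethylsilyloxy)dauc-7-ene-4β,9-diol (C9 epimers) | CC(C)(C)[Si](C)(C)O[C@H]1C=C(C)C(O)C[C@@]2(C)CC[C@@](O)(C(C)C)[C@H]12 | intermediate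
16 | N-[6α-(tert-butyldimethylsilyloxy)-4β-hydroxydauc-7-en-9-yl]-2-nitrobenzenesulfonohydrazide (sulfonyl and daucenyl on the same nitrogen) | CC(C)(C)[Si](C)(C)O[C@H]1C=C(C)C(N(N)S(=O)(=O)c3ccccc3[N+](=O)[O-])C[C@@]2(C)CC[C@@](O)(C(C)C)[C@H]12 | intermediate
17 | [6α-(tert-butyldimethylsilyloxy)-4β-hydroxydauc-7-en-9-yl]diazene | CC(C)(C)[Si](C)(C)O[C@H]1C=C(C)C(N=N)C[C@@]2(C)CC[C@@](O)(C(C)C)[C@H]12 | intermediate
18 | 6α-(tert-butyldimethylsilyloxy)dauc-8-en-4β-ol | CC(C)(C)[Si](C)(C)O[C@H]1CC(C)=CC[C@@]2(C)CC[C@@](O)(C(C)C)[C@H]12 | intermediate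
19 | dauc-8-ene-4β,6α-diol | O[C@H]1CC(C)=CC[C@@]2(C)CC[C@@](O)(C(C)C)[C@H]12 | intermediate
20 | 8α,9α-epoxydaucane-4β,6α-diol | O[C@H]1C[C@@]2(C)O[C@H]2C[C@@]2(C)CC[C@@](O)(C(C)C)[C@H]12 | intermediate
21 | 3,4-dimethoxybenzoyl chloride | COc1ccc(C(Cl)=O)cc1OC | starting material
22 | 8α,9α-epoxy-4β-hydroxydaucan-6α-yl 3,4-dimethoxybenzoate | COc1ccc(C(=O)O[C@H]2C[C@@]3(C)O[C@H]3C[C@@]3(C)CC[C@@](O)(C(C)C)[C@H]23)cc1OC | target

Total step count: 10. Longest linear sequence: 10 steps (1/2 → 22).

Steps most likely to fail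

Step 2. The enantio-induction on the five-membered enone may be incomplete. The aldehyde may discriminate poorly between the methyl and the butenyl arm on C1 when it approaches C5. Acrolein may also oligomerise in the presence of Lewis-acidic aluminium species. The fallback separates the two bond formations. Setting out from 5, the same copper-catalysed methyl addition is run and enolate 8 is quenched with Me3SiOTf to give (S)-3-methyl-3-(3-methylbut-3-enyl)-1-(trimethylsilyloxy)cyclopentene F1, which can be purified. MeLi in THF at 0 °C converts it into the regiodefined lithium (S)-3-methyl-3-(3-methylbut-3-enyl)cyclopent-1-en-1-olate F2. Acrolein at −78 °C should then give the anti aldol through the lithium chair transition state, and the route is rejoined at 9.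

Step 6. The ene reaction may be slow at the C7 terminus next to the bulky silyloxy group, the C8 methyl may be oxidised in competition, or the carbinol may be over-oxidised. The fallback moves the alkene through the C6 ketone instead and sets out from 14.
- Bu4NF frees dauc-7-ene-4β,6α-diol F3.
- MnO2 in CH2Cl2 oxidises the allylic alcohol to 4β-hydroxydauc-7-en-6-one F4.
- Me3SiOTf/Et3N in CH2Cl2 gives the extended, endocyclic 4β,6-bis(trimethylsilyloxy)dauca-6,8-diene F5, which also masks the C4 hydroxyl against retro-aldol cleavage.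
- Bu4NF/AcOH in THF at −78 → 0 °C protonates C7 kinetically and frees the C4 hydroxyl to give 4β-hydroxydauc-8-en-6-one F6.
- Me4NBH(OAc)3 in MeCN/AcOH at −20 °C, bound to the β-hydroxyl on C4, delivers hydride to the β face of C6 (Evans–Saksena reduction).

This fallback rejoins the route at 19 and makes steps 6 to 8 unnecessary.

Step 7. Mitsunobu activation of the C9 carbinol, which sits beside the methyl-bearing alkene carbon, may be sluggish, and elimination to a diene may compete. The fallback sets out from 15. MnO2 gives 6α-(tert-butyldimethylsilyloxy)-4β-hydroxydauc-7-en-9-one F7, and TsNHNH2 in EtOH with catalytic AcOH gives its 4-methylbenzenesulfonylhydrazone F8. Catecholborane in CHCl3 at 0 °C followed by NaOAc·3H2O at 60 °C reduces the hydrazone; the allylic diazene so formed loses N2 with hydrogen transfer to C7. The route is rejoined at 18.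

Further compounds
F1 | step 2 | (S)-3-methyl-3-(3-methylbut-3-enyl)-1-(trimethylsilyloxy)cyclopentene | C[Si](C)(C)OC1=C[C@@](C)(CCC(C)=C)CC1
F2 | step 2 | lithium (S)-3-methyl-3-(3-methylbut-3-enyl)cyclopent-1-en-1-olate | [Li]OC1=C[C@@](C)(CCC(C)=C)CC1
F3 | step 6 | dauc-7-ene-4β,6α-diol | O[C@H]1C=C(C)CC[C@@]2(C)CC[C@@](O)(C(C)C)[C@H]12
F4 | step 6 | 4β-hydroxydauc-7-en-6-one | O=C1C=C(C)CC[C@@]2(C)CC[C@@](O)(C(C)C)[C@H]12
F5 | step 6 | 4β,6-bis(trimethylsilyloxy)dauca-6,8-diene | C[Si](C)(C)OC1=CC(C)=CC[C@@]2(C)CC[C@@](O[Si](C)(C)C)(C(C)C)[C@H]12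
F6 | step 6 | 4β-hydroxydauc-8-en-6-one | O=C1CC(C)=CC[C@@]2(C)CC[C@@](O)(C(C)C)[C@H]12
F7 | step 7 | 6α-(tert-butyldimethylsilyloxy)-4β-hydroxydauc-7-en-9-one | CC(C)(C)[Si](C)(C)O[C@H]1C=C(C)C(=O)C[C@@]2(C)CC[C@@](O)(C(C)C)[C@H]12
F8 | step 7 | 6α-(tert-butyldimethylsilyloxy)-4β-hydroxydauc-7-en-9-one 4-methylbenzenesulfonylhydrazone | CC(C)(C)[Si](C)(C)O[C@H]1C=C(C)C(=NNS(=O)(=O)c3ccc(C)cc3)C[C@@]2(C)CC[C@@](O)(C(C)C)[C@H]12
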